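**Strategy**

Everything rests on cutting the C3a–O bond of the target, which leads back to a flat dihydrobenzofuran arene. The key step exploits the position of C3a, the one tetrahedral carbon common to the furan ring and the carbocycle, para to the C6 oxygen: singlet oxygen bridges C3a and C6, and opening of the bridge at C6 delivers in one operation the C3a carbinol oxygen, the C6 ketone, the C7=C7a vinylogous ester and a C4/C6 diketone with C5 as its only carbon acid. The precursor is an alkene-free 4,6-dihydroxy-7-isobutyryl-2,3-dihydrobenzofuran whose single stereocentre, C2, carries a triethylsilyloxyisopropyl group. C5 is then prenylated and methylated.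

Key step: step 9

Remark on the chemistry: benzofuran numbering (O1, C2, C3, C3a, C4 to C7, C7a) is used for the bicycle, the target is the (2S,3aR,5S) isomer, and the D-fructose-derived ketone of the Shi epoxidation is assumed to give the (R)-epoxide of an ArCH2CH=CMe2 unit, as it does with other trisubstituted alkenes.

**Route**

Step 1
Reactants: 1 phloroglucinol; 2 isobutyryl chloride
Product: 3 phlorisobutyrophenone
Conditions: AlCl3 (4 equiv), PhNO2, rt to 65 °C; then ice, 1 M HCl
Reagents that add atoms: isobutyryl chloride (2), CC(C)C(=O)Cl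
Why: Friedel–Crafts acylation of the symmetrical triol should stop after one acyl group, because the chelated aryl ketone deactivates the ring.

Step 2
Reactants: 3 phlorisobutyrophenone; 4 prenyl bromide
Product: 5 3-prenylphlorisobutyrophenone
Conditions: 10% aq. KOH (1 equiv), 0 °C, slow addition of 4 (0.9 equiv)
Reagents that add atoms: prenyl bromide (4), CC(C)=CCBr
Why: C-alkylation of the ambident phloroglucinol phenolate by a soft allylic bromide in water is the classical C-prenylation of acylphloroglucinols; the two free ring carbons are equivalent and a deficit of bromide limits double prenylation.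

Step 3
Reactants: 5 3-prenylphlorisobutyrophenone
Product: 6 4,6-di-O-benzyl ether with the 2-hydroxyl free
Conditions: BnBr (2.05 equiv), K2CO3 (2.2 equiv), acetone, reflux
Reagents that add atoms: benzyl bromide, BrCc1ccccc1
Why: Williamson etherification should take the para 4-hydroxyl (most acidic, not chelated) and then the less hindered 6-hydroxyl, while the 2-hydroxyl, wedged between the prenyl and acyl groups and held in the hydrogen bond to the ketone, stays free.

Step 4
Reactants: 6 4,6-di-O-benzyl ether
Product: 7 2-O-acetate of 6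
Conditions: Ac2O (1.5 equiv), pyridine, 4-(dimethylamino)pyridine (cat.), rt
Reagents that add atoms: acetic anhydride, CC(=O)OC(C)=O
Why: Nucleophile-catalysed acetylation caps the last phenol, so that the ring is not oxidised by the dioxirane and the epoxide made next has no internal nucleophile until base is added.

Step 5
Reactants: 7 2-O-acetate
Product: 8 (R)-epoxide of the prenyl group (acetate)
Conditions: 1,2:4,5-di-O-isopropylidene-β-D-erythro-2,3-hexodiulo-2,6-pyranose (0.3 equiv), Oxone (2KHSO5·KHSO4·K2SO4), K2CO3, Bu4NHSO4 (cat.), MeCN/CH2(OMe)2/aq. Na2B4O7 buffer, pH 10.5, 0 °C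
Reagents that add atoms: potassium peroxymonosulfate (KHSO5, the active salt of Oxone), [K+].[O-]S(=O)(=O)OO
Why: Shi asymmetric epoxidation: the chiral dioxirane formed from the ketone and KHSO5 transfers oxygen to the trisubstituted alkene through a spiro transition state, so the catalyst alone sets the (R) centre.

Step 6
Reactants: 8 (R)-epoxide acetate
Product: 10 (S)-2-(2-hydroxypropan-2-yl)-dihydrobenzofuran, via phenol epoxide 9 (not isolated)
Conditions: K2CO3 (0.2 equiv), MeOH, 0 °C to rt
Reagents that add atoms: none
Why: Methanolysis of the aryl acetate frees the only phenoxide, which opens the oxirane by 5-exo-tet SN2 attack at the secondary carbon with inversion (R to S at C2); basic conditions favour this mode over the 6-endo chromanol.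

Step 7
Reactants: 10 (S)-dihydrobenzofuran carbinol
Product: 11 triethylsilyl ether of 10
Conditions: Et3SiOTf (1.5 equiv), 2,6-lutidine (3 equiv), CH2Cl2, −78 to 0 °C
Reagents that add atoms: triethylsilyl trifluoromethanesulfonate, CC[Si](CC)(CC)OS(=O)(=O)C(F)(F)F
Why: Silylation of a tertiary alcohol with a silyl triflate and a hindered pyridine base is standard; no phenol is free, and the ether enlarges the C2 group for the face selection in step 9.

Step 8
Reactants: 11 triethylsilyl ether
Product: 12 4,6-dihydroxy arene
Conditions: H2 (1 atm), 10% Pd/C, EtOAc, rt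
Reagents that add atoms: none
Why: Hydrogenolysis of the two benzyl aryl ethers should be clean, since no alkene is left, the hindered chelated aryl ketone resists reduction and the tertiary silyl ether is stable in neutral ethyl acetate.

Step 9
Reactants: 12 4,6-dihydroxy arene
Product: 15 C3a para-quinol, via endoperoxide 13 (not isolated), via hydroperoxide 14 (not isolated)
Conditions: O2, 5,10,15,20-tetraphenylporphyrin (1 mol%), white LED, CH2Cl2, −40 °C; then Me2S (3 equiv), −40 °C to rt
Reagents that add atoms: dioxygen, O=O
Why: Sensitised singlet oxygen should add suprafacially across the para carbons C3a and C6 of the electron-rich arene in a [4+2] cycloaddition, which forms the C3a–O bond and the peroxide-bridged bicycle 13; its only new ring, the 2,3-dioxabicyclo[2.2.2]octadiene bridge, is thus closed by concerted cycloaddition. The bridge then opens at C6, a peroxy hemiketal carbon, to the C6 ketone and the C3a hydroperoxide 14, which Me2S reduces to the carbinol in the same flask. The closest known reaction is the sensitised photooxygenation of para-alkylphenols to para-peroxyquinols followed by reduction. The new stereocentre C3a is controlled by C2: oxygen should approach the flat arene on the face opposite the bulky triethylsilyloxyisopropyl group, so the C3a oxygen ends trans to it. The step needs positional selectivity for C3a over the open C5 position; C3a/C6 is the only para pair that ends on a hydroxyl-bearing carbon without a deactivated partner (C4/C7 carries the acyl group at C7, and C5/C7a has no hydroxyl at which a bridge could collapse), and attack at C5 remains the main risk. The Schenck ene reaction cannot compete because the substrate holds no alkene.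

Step 10
Reactants: 15 C3a para-quinol
Product: 17 C3a triethylsilyl ether of the quinol, via bis-silyl enol ether 16 (not isolated)
Conditions: Et3SiOTf (2.5 equiv), 2,6-lutidine (4 equiv), CH2Cl2, −78 to 0 °C; then MeOH, 0 °C
Reagents that add atoms: triethylsilyl trifluoromethanesulfonate, CC[Si](CC)(CC)OS(=O)(=O)C(F)(F)F
Why: Silylation with the silyl triflate should cover the hindered C3a carbinol and the enol oxygen alike, and methanol then cleaves only the labile vinylogous silyl ester; the tertiary ether that remains blocks the α-ketol and will screen one face of C5, and no prenyl group is yet present to suffer acid.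

Step 11
Reactants: 17 C3a silyl ether; 4 prenyl bromide
Product: 18 C5-prenyl enol
Conditions: NaOMe (1.0 equiv), MeOH, 0 °C; 4 (1.1 equiv), 0 °C to rt
Reagents that add atoms: prenyl bromide (4), CC(C)=CCBr
Why: C-alkylation of the cyclic 1,3-diketone enolate at C5, its only carbon acid, by a soft allylic bromide in a protic solvent that hydrogen-bonds the enolate oxygens is the classical C-prenylation of acylphloroglucinol-derived diketones; the product is an enol, so C5 is not yet stereogenic.

Step 12
Reactants: 18 C5-prenyl enol; 19 iodomethane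
Product: 20 bis(triethylsilyl) ether of the target
Conditions: K2CO3 (1.5 equiv), MeI (5 equiv), acetone, rt
Reagents that add atoms: iodomethane (19), CI
Why: C-methylation of the planar 2-substituted 1,3-diketone enolate should occur on the face opposite the pseudoaxial C3a silyloxy group, so that methyl ends trans and prenyl cis to the C3a oxygen (5S); the non-nucleophilic base avoids retro-Claisen opening of the now non-enolisable triketone.

Step 13
Reactants: 20 bis(triethylsilyl) ether
Product: 21 target CNP0220605.1
Conditions: HF·pyridine, pyridine, THF, 0 °C to rt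
Reagents that add atoms: none
Why: Fluoride-driven desilylation of both tertiary silyl ethers under buffered, weakly acidic conditions should spare the base-sensitive α-ketol and the prenyl alkene.

**Compound list**

1 | phloroglucinol (benzene-1,3,5-triol) | Oc1cc(O)cc(O)c1 | starting material
2 | isobutyryl chloride (2-methylpropanoyl chloride) | CC(C)C(=O)Cl | starting material
3 | phlorisobutyrophenone, 2-methyl-1-(2,4,6-trihydroxyphenyl)propan-1-one | CC(C)C(=O)c1c(O)cc(O)cc1O | intermediate
4 | prenyl bromide (1-bromo-3-methylbut-2-ene) | CC(C)=CCBr | starting material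
5 | 2-methyl-1-[2,4,6-trihydroxy-3-(3-methylbut-2-en-1-yl)phenyl]propan-1-one | CC(C)C(=O)c1c(O)cc(O)c(CC=C(C)C)c1O | intermediate
6 | 1-[4,6-bis(benzyloxy)-2-hydroxy-3-(3-methylbut-2-en-1-yl)phenyl]-2-methylpropan-1-one | CC(C)C(=O)c1c(O)c(CC=C(C)C)c(OCc2ccccc2)cc1OCc1ccccc1 | intermediate
7 | 3,5-bis(benzyloxy)-2-(2-methylpropanoyl)-6-(3-methylbut-2-en-1-yl)phenyl acetate | CC(C)C(=O)c1c(OC(C)=O)c(CC=C(C)C)c(OCc2ccccc2)cc1OCc1ccccc1 | intermediate
8 | 3,5-bis(benzyloxy)-2-{[(2R)-3,3-dimethyloxiran-2-yl]methyl}-6-(2-methylpropanoyl)phenyl acetate | CC(C)C(=O)c1c(OC(C)=O)c(C[C@H]2OC2(C)C)c(OCc2ccccc2)cc1OCc1ccccc1 | intermediate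
9 | 1-[4,6-bis(benzyloxy)-3-{[(2R)-3,3-dimethyloxiran-2-yl]methyl}-2-hydroxyphenyl]-2-methylpropan-1-one (present as its phenoxide) | CC(C)C(=O)c1c(O)c(C[C@H]2OC2(C)C)c(OCc2ccccc2)cc1OCc1ccccc1 | intermediate
10 | 1-[(2S)-4,6-bis(benzyloxy)-2-(2-hydroxypropan-2-yl)-2,3-dihydro-1-benzofuran-7-yl]-2-methylpropan-1-one | CC(C)C(=O)c1c2O[C@H](C(C)(C)O)Cc2c(OCc2ccccc2)cc1OCc1ccccc1 | intermediate
11 | 1-[(2S)-4,6-bis(benzyloxy)-2-{2-[(triethylsilyl)oxy]propan-2-yl}-2,3-dihydro-1-benzofuran-7-yl]-2-methylpropan-1-one | CC(C)C(=O)c1c2O[C@H](C(C)(C)O[Si](CC)(CC)CC)Cc2c(OCc2ccccc2)cc1OCc1ccccc1 | intermediate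
12 | 1-[(2S)-4,6-dihydroxy-2-{2-[(triethylsilyl)oxy]propan-2-yl}-2,3-dihydro-1-benzofuran-7-yl]-2-methylpropan-1-one | CC(C)C(=O)c1c2O[C@H](C(C)(C)O[Si](CC)(CC)CC)Cc2c(O)cc1O | intermediate
13 | endoperoxide of 12: O–O bridge from C3a to C6 on the face opposite the C2 side chain, hydroxyl on C6, double bonds C4=C5 and C7=C7a | CC(C)C(=O)C1=C2O[C@H](C(C)(C)O[Si](CC)(CC)CC)C[C@@]23OO[C@]1(O)C=C3O | intermediate
14 | (2S)-3a-hydroperoxy-4-hydroxy-7-(2-methylpropanoyl)-2-{2-[(triethylsilyl)oxy]propan-2-yl}-3,3a-dihydro-1-benzofuran-6(2H)-one, hydroperoxy group trans to the C2 side chain | CC(C)C(=O)C1=C2O[C@H](C(C)(C)O[Si](CC)(CC)CC)C[C@]2(OO)C(O)=CC1=O | intermediate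
15 | (2S)-3a,4-dihydroxy-7-(2-methylpropanoyl)-2-{2-[(triethylsilyl)oxy]propan-2-yl}-3,3a-dihydro-1-benzofuran-6(2H)-one, C3a hydroxyl trans to the C2 side chain | CC(C)C(=O)C1=C2O[C@H](C(C)(C)O[Si](CC)(CC)CC)C[C@]2(O)C(O)=CC1=O | intermediate
16 | 15 carrying triethylsilyl groups on the C3a oxygen and on the C4 enol oxygen | CC(C)C(=O)C1=C2O[C@H](C(C)(C)O[Si](CC)(CC)CC)C[C@]2(O[Si](CC)(CC)CC)C(O[Si](CC)(CC)CC)=CC1=O | intermediate
17 | 15 carrying a triethylsilyl group on the C3a oxygen only (C4 enol free) | CC(C)C(=O)C1=C2O[C@H](C(C)(C)O[Si](CC)(CC)CC)C[C@]2(O[Si](CC)(CC)CC)C(O)=CC1=O | intermediate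
18 | 5-(3-methylbut-2-en-1-yl) derivative of 17 (C4 enol) | CC(C)C(=O)C1=C2O[C@H](C(C)(C)O[Si](CC)(CC)CC)C[C@]2(O[Si](CC)(CC)CC)C(O)=C(CC=C(C)C)C1=O | intermediate
19 | iodomethane | CI | starting material
20 | (2S,3aR,5S)-5-methyl-5-(3-methylbut-2-en-1-yl)-7-(2-methylpropanoyl)-3a-[(triethylsilyl)oxy]-2-{2-[(triethylsilyl)oxy]propan-2-yl}-2,3,3a,5-tetrahydro-1-benzofuran-4,6-dione | CC(C)=CC[C@@]1(C)C(=O)C(C(=O)C(C)C)=C2O[C@H](C(C)(C)O[Si](CC)(CC)CC)C[C@]2(O[Si](CC)(CC)CC)C1=O | intermediate
21 | (2S,3aR,5S)-3a-hydroxy-2-(2-hydroxypropan-2-yl)-5-methyl-5-(3-methylbut-2-en-1-yl)-7-(2-methylpropanoyl)-2,3,3a,5-tetrahydro-1-benzofuran-4,6-dione (CNP0220605.1) | CC(C)=CC[C@@]1(C)C(=O)C(C(=O)C(C)C)=C2O[C@H](C(C)(C)O)C[C@]2(O)C1=O | target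

**Step count and risks**

Total step count: 13. Longest linear sequence: 13 steps (1 to 21).

Steps most likely to fail:

Step 9. Singlet oxygen may attack the unsubstituted, doubly activated C5 position and lead to over-oxidation, and the remote C2 group may discriminate the two arene faces only partly. Fallback: block C5 before the oxidation. Setting out from 12, bromination at the only free ring position (N-bromosuccinimide, CH2Cl2, −78 °C) would give the 5-bromo arene F1. The same sensitised photooxygenation would then pass through the bromo endoperoxide F2 and the bromo hydroperoxide F3, which Me2S would reduce to the 5-bromo quinol F4. Aqueous Na2SO3 in THF at 0 °C would take the positive bromine off the 2-bromo-1,3-diketone, and the route is rejoined at 15. This fallback addresses the positional problem only; face selection still rests on C2.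

Step 12. Iodomethane may fail to distinguish the two faces of the C5 enolate, and O-methylation may compete. Fallback: reverse the order of the two C5 alkylations and let a chiral catalyst choose the face. Setting out from 17, methylation (MeI, 1 equiv, K2CO3, acetone) would give the 5-methyl enol F5. A Tsuji–Trost allylation of F5 with 3-methylbut-2-en-1-yl acetate and Et3N would then use Pd2(dba)3 (zerovalent palladium) and one enantiomer of N,N'-(cyclohexane-1,2-diyl)bis[2-(diphenylphosphanyl)benzamide] in CH2Cl2; both ligand enantiomers would be tried to find the matched one. The soft enolate should attack the unsubstituted terminus of the allyl complex, and the route is rejoined at 20.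

Step 11. The ambident enolate may be alkylated on oxygen, or twice at C5. Fallback: replace the SN2 alkylation by a Tsuji–Trost allylation through a π-allyl palladium complex. Setting out from 17, treatment with 3-methylbut-2-en-1-yl acetate and Et3N and Pd(PPh3)4 (zerovalent palladium) in THF at rt should funnel any O-allylated enol ether back through the allyl complex to the C5-prenyl compound; the route is rejoined at 18 and no compound outside the list is made (entry F0).

Further compounds
F1 | step 9 | 1-[(2S)-5-bromo-4,6-dihydroxy-2-{2-[(triethylsilyl)oxy]propan-2-yl}-2,3-dihydro-1-benzofuran-7-yl]-2-methylpropan-1-one | CC(C)C(=O)c1c2O[C@H](C(C)(C)O[Si](CC)(CC)CC)Cc2c(O)c(Br)c1O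
F2 | step 9 | 5-bromo analogue of endoperoxide 13 | CC(C)C(=O)C1=C2O[C@H](C(C)(C)O[Si](CC)(CC)CC)C[C@@]23OO[C@]1(O)C(Br)=C3O
F3 | step 9 | 5-bromo analogue of hydroperoxide 14 | CC(C)C(=O)C1=C2O[C@H](C(C)(C)O[Si](CC)(CC)CC)C[C@]2(OO)C(O)=C(Br)C1=O
F4 | step 9 | 5-bromo analogue of quinol 15 | CC(C)C(=O)C1=C2O[C@H](C(C)(C)O[Si](CC)(CC)CC)C[C@]2(O)C(O)=C(Br)C1=O
F5 | step 12 | 5-methyl derivative of 17 (C4 enol) | CC(C)C(=O)C1=C2O[C@H](C(C)(C)O[Si](CC)(CC)CC)C[C@]2(O[Si](CC)(CC)CC)C(O)=C(C)C1=O
F0 | step 11 | none | none
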